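**Retrosynthetic overview**
- The strategy rests on ring A (C1–C5, C10; ent-kaurane numbering): quaternary C4 (CH3, C19H2OAc) cis to the C5 hydroxymethyl (C6), oxygen at C1 and quaternary C10. This is a masked cis-1,2-dicarboxylate on a 4-oxygenated cyclohexane, cut at C3–C4 and C5–C10 into a 2-silyloxydiene and citraconic anhydride (ring A first). The adduct is resolved, and C6 told apart from C19, by alkaloid-catalysed methanolysis.
- An enolate at C10 would expel the C20 oxygen, so the C1 carbonyl is used to do this on purpose (C10=C20 enone, then 1α-ol, then epoxide). The C10 radical from the epoxide adds to an acrylate anti to C6 and O1 and closes the 7,20-lactone (second ring).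
- A bromoacetal on O1 delivers C11–C12 to C9 by radical cyclisation with allyl transfer to C8. C8 is then quaternised, and lactol methylenation plus ring-closing metathesis close ring C (third ring).
- Ring D (fourth) closes by 5-exo vinyl-radical cyclisation C16→C13. The end game is acetylation of O1/O19, allylic oxidation to the 15-oxo-16-ene and release of C6–OH.

Key step: step 4

Conventions: ent-kaurane numbering throughout; α is the face of ring A that carries C19, C6 and C20; TBS = tert-butyldimethylsilyl, TBDPS = tert-butyldiphenylsilyl, PMB = 4-methoxybenzyl.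
Assumption: the sense of induction of the cinchona catalyst on this substituted anhydride is taken to be the one that opens the needed enantiomer at C6; if the mirror image reacts faster, the pseudo-enantiomeric catalyst (DHQ)2AQN is used instead.

**Route**

Step 1
Reactants: 1 3-[(tert-butyldimethylsilyl)oxy]propanal; 2 vinylmagnesium bromide
Product: 3 (±)-5-[(tert-butyldimethylsilyl)oxy]pent-1-en-3-ol
Conditions: THF, −78 → 0 °C; aq. NH4Cl
Reagents that add atoms: none
Why: Grignard 1,2-addition to an aldehyde; the carbinol centre is racemic and is removed in step 2.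

Step 2
Reactants: 3 (±)-5-[(tert-butyldimethylsilyl)oxy]pent-1-en-3-ol
Product: 4 5-[(tert-butyldimethylsilyl)oxy]pent-1-en-3-one
Conditions: Dess–Martin periodinane, CH2Cl2, 0 → 23 °C; used without storage
Reagents that add atoms: none
Why: Dess–Martin oxidation of a secondary allylic alcohol gives the vinyl ketone under neutral conditions that spare the β-silyloxy group.

Step 3
Reactants: 4 5-[(tert-butyldimethylsilyl)oxy]pent-1-en-3-one
Product: 5 (Z)-3,5-bis[(tert-butyldimethylsilyl)oxy]penta-1,3-diene (C3=C2–C1(OTBS)=C10–C20H2OTBS)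
Conditions: TBSOTf, Et3N, CH2Cl2, −78 → 0 °C
Reagents that add atoms: tert-butyldimethylsilyl trifluoromethanesulfonate, CC(C)(C)[Si](C)(C)OS(=O)(=O)C(F)(F)F
Why: Soft enolisation (silyl triflate/amine) silylates the carbonyl oxygen and removes a C10 proton without a free enolate, and should give the Z(O) enol ether (C20 arm trans to the vinyl group), which avoids A(1,3) strain.

Step 4
Reactants: 5 (Z)-3,5-bis[(tert-butyldimethylsilyl)oxy]penta-1,3-diene; 6 citraconic anhydride
Product: 7 (±)-cis-fused ring-A anhydride adduct, C19, C6 and C20 all on the α face (needed enantiomer drawn)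
Conditions: PhMe, BHT (cat.), 80 °C
Reagents that add atoms: none
Why: Concerted, asynchronous normal-demand [4+2] cycloaddition of a 2-silyloxy-1,3-diene with a cyclic anhydride, a known Diels–Alder class. Ring A closes as the cycloadduct by suprafacial formation of C5–C10 and C3–C4. C10, the enol-ether β-carbon with the largest HOMO coefficient, bonds to the unsubstituted and more electrophilic C5, so the methyl-bearing C4 bonds to the unhindered CH2 terminus C3; sterics and electronics agree. C4 and C5 are cis because the dienophile is cyclic; C10 is set relative to C5 by the endo transition state and the Z(O) diene geometry, which places the C20 arm on the face of the anhydride. The step needs endo and para-type selectivity, secured by the anhydride carbonyls and the 2-silyloxy group. Absolute configuration is not set here; the adduct is racemic and is resolved in step 5, and the enol ether left at C1=C2 is the masked C1 ketone.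

Step 5
Reactants: 7 (±)-ring-A anhydride adduct
Product: 8 hemiester (C19 carboxylic acid, C6 methyl ester), single enantiomer
Conditions: (DHQD)2AQN (10 mol %), MeOH (0.55 equiv), Et2O, −40 °C, stopped near half conversion; cold aq. citric acid; acid separated from unreacted anhydride on silica
Reagents that add atoms: methanol, CO
Why: Cinchona-alkaloid-catalysed alcoholysis of a cyclic anhydride run as a kinetic resolution: in the matched enantiomer the catalyst-preferred carbonyl is the less hindered C6 one (on tertiary C5) and is opened fast, whereas in the mirror image it is the neopentyl C19 carbonyl, so that enantiomer should remain as anhydride.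

Step 6
Reactants: 8 hemiester
Product: 10 C6 TBDPS ether C19 carboxylic acid, via lithium hydroxy carboxylate 9 (not isolated)
Conditions: LiBEt3H (3.3 equiv), THF, 0 °C; MeOH quench, concentrate; TBDPSCl, imidazole, DMF, 23 °C; aq. K2CO3–MeOH, then pH 4 buffer
Reagents that add atoms: tert-butyl(chloro)diphenylsilane, CC(C)(C)[Si](Cl)(c1ccccc1)c1ccccc1; lithium triethylborohydride, [Li+].CC[BH-](CC)CC (its lithium stays in 9 only)
Why: Lithium triethylborohydride reduces the methyl ester but not the lithium carboxylate (chemoselective hemiester reduction), and silylating the hydroxy carboxylate before any acidification prevents lactonisation; the silyl ester is hydrolysed on basic work-up.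

Step 7
Reactants: 10 C6 TBDPS ether C19 carboxylic acid
Product: 11 C19 primary alcohol
Conditions: LiAlH4, THF, 0 → 23 °C
Reagents that add atoms: none
Why: LiAlH4 reduction of a carboxylic acid to the neopentyl alcohol; silyl ethers and the silyl enol ether are inert to hydride.

Step 8
Reactants: 11 C19 primary alcohol
Product: 12 C19 PMB ether
Conditions: KHMDS, PMBBr, THF, −78 → −20 °C
Reagents that add atoms: 4-methoxybenzyl bromide, COc1ccc(CBr)cc1
Why: Williamson etherification with a reactive benzylic bromide at low temperature should outrun O→O silyl migration, and basic conditions leave the enol ether untouched.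

Step 9
Reactants: 12 C19 PMB ether
Product: 13 β-hydroxy ketone (C1 ketone, C20 alcohol)
Conditions: 1 M aq. HCl, THF, 0 → 23 °C
Reagents that add atoms: none
Why: Acid hydrolysis cleaves the silyl enol ether to the C1 ketone and the primary TBS ether, both far more labile than the TBDPS and PMB ethers; the configuration at C10 is of no consequence.

Step 10
Reactants: 13 β-hydroxy ketone
Product: 15 C10=C20 α-methylene ketone, via primary mesylate 14 (not isolated)
Conditions: MsCl, Et3N, CH2Cl2, 0 °C; then DBU, 23 °C; used crude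
Reagents that add atoms: methanesulfonyl chloride, CS(=O)(=O)Cl (its atoms stay in 14 only)
Why: Mesylation followed by E1cB elimination through the C1 ketone enolate turns the inherent lability of the C20 oxygen into a regiodefined exocyclic enone.

Step 11
Reactants: 15 C10=C20 α-methylene ketone
Product: 16 allylic alcohol (1α-OH, cis to the C6 and C19 arms)
Conditions: NaBH4, CeCl3·7H2O, MeOH, −78 → −40 °C
Reagents that add atoms: none
Why: Luche 1,2-reduction in which hydride should arrive on the ring face opposite to the C6 and C19 arms, setting C1 with its oxygen on the α face.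

Step 12
Reactants: 16 allylic alcohol
Product: 17 O1 2-bromo-1-ethoxyethyl mixed acetal (both acetal epimers expected)
Conditions: ethyl vinyl ether, NBS, CH2Cl2, −40 → 0 °C
Reagents that add atoms: ethyl vinyl ether, C=COCC; N-bromosuccinimide, O=C1CCC(=O)N1Br
Why: Bromoacetalisation: NBS activates the electron-rich vinyl ether and the C1 alcohol captures the oxocarbenium ion, giving a group that protects O1 and carries the radical precursor for step 16.

Step 13
Reactants: 17 bromoacetal
Product: 18 C10,C20 spiro-epoxide (both epoxide epimers acceptable)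
Conditions: m-CPBA, NaHCO3, CH2Cl2, 0 °C
Reagents that add atoms: 3-chloroperoxybenzoic acid, O=C(OO)c1cccc(Cl)c1
Why: Prilezhaev epoxidation of the only alkene, a 1,1-disubstituted exocyclic one; both epoxide epimers converge on the same planar C10 radical.

Step 14
Reactants: 18 spiro-epoxide; 19 2,2,2-trifluoroethyl acrylate
Product: 21 spirolactone (7,20-olide; C10 quaternary), via open-chain trifluoroethyl ester 20 (not isolated)
Conditions: Cp2TiCl2 (30 mol %), Zn, 2,4,6-collidine·HCl, THF, 23 °C
Reagents that add atoms: none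
Why: Nugent–RajanBabu titanocene(III) opening of the epoxide gives the tertiary C10 radical, which adds (Giese) to the acrylate from the face opposite to the α-oriented O1 and C6 groups and so sets C10 (C20 α, C9 β); the C20 titanium alkoxide then lactonises onto the activated ester.

Step 15
Reactants: 21 spirolactone
Product: 23 α,β-unsaturated spirolactone (C8=C9), via α-phenylselenide 22 (not isolated)
Conditions: LDA, THF, −78 °C; PhSeBr; then H2O2, pyridine, CH2Cl2, 0 → 23 °C
Reagents that add atoms: phenylselenyl bromide, Br[Se]c1ccccc1 (its PhSe group stays in 22 only)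
Why: α-Selenenylation of the lactone enolate and selenoxide syn-elimination install the C8=C9 acceptor.

Step 16
Reactants: 23 α,β-unsaturated spirolactone; 24 allyltributylstannane
Product: 25 acetal-bridged tricyclic lactone with C8 allyl (epimers at C8 and at the acetal carbon expected)
Conditions: AIBN (cat.), PhH (0.02 M), 80 °C
Reagents that add atoms: none
Why: Ueno–Stork cyclisation: the acetal-tethered primary radical adds 6-exo to C9 axially, hence on the lactone face of C1, which sets C9 with C11 cis to C1; the resulting α-lactone radical is trapped by the stannane (Keck allyl transfer), which introduces C14.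

Step 17
Reactants: 25 acetal-bridged tricyclic lactone; 26 2,3-dibromopropene
Product: 27 C8-quaternary lactone (2-bromoallyl C15 cis to H-9, allyl C14 cis to C11)
Conditions: LDA, THF–DMPU, −78 → −30 °C
Reagents that add atoms: none
Why: Enolate alkylation with a reactive allylic bromide forms quaternary C8; the electrophile should enter anti to the adjacent pseudoaxial C11 (the convex face, cis to H-9), which places C15 and C14 as in the target.

Step 18
Reactants: 27 C8-quaternary lactone
Product: 28 lactol (O1–C12 hemiacetal)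
Conditions: 1 M aq. HCl, THF, 23 °C
Reagents that add atoms: water, O
Why: Mild acid hydrolysis of the cyclic mixed acetal, to which the PMB and TBDPS ethers, the lactone and the vinyl bromide are inert.

Step 19
Reactants: 28 lactol
Product: 29 hydroxy triene (1α-OH free; C9 allyl; C8 allyl and 2-bromoallyl)
Conditions: Ph3PCH3Br, KOtBu, THF, 0 → 23 °C
Reagents that add atoms: methyltriphenylphosphonium bromide, C[P+](c1ccccc1)(c1ccccc1)c1ccccc1.[Br-]
Why: Wittig methylenation of the lactol through its open hydroxy aldehyde turns C11–C12 into the C9 allyl group and frees O1, the neopentyl lactone carbonyl being inert to the ylide.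

Step 20
Reactants: 29 hydroxy triene
Product: 30 cis-fused cyclohexene lactone (ring C, C12=C13)
Conditions: Grubbs II catalyst (5 mol %), CH2Cl2, 40 °C
Reagents that add atoms: none
Why: Ring-closing metathesis of the two cis-disposed allyl groups closes ring C with the alkene at C12=C13, the 2-bromoalkene being unreactive towards the ruthenium carbene.

Step 21
Reactants: 30 cis-fused cyclohexene lactone
Product: 31 tetracyclic 16-ene (1α-OH, 19-O-PMB, 6-O-TBDPS)
Conditions: Bu3SnH, AIBN (cat.), PhH (0.05 M), 80 °C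
Reagents that add atoms: none
Why: Vinyl-radical 5-exo-trig cyclisation from C16 onto C13 closes ring D as the bicyclo[3.2.1]octane with the exocyclic methylene; C13 is fixed by the bridging geometry, and a fairly high tin hydride concentration should trap the C12 radical before rearrangement.

Step 22
Reactants: 31 tetracyclic 16-ene
Product: 32 1α,19-diol (6-O-TBDPS)
Conditions: DDQ, CH2Cl2–pH 7 buffer, 0 → 23 °C
Reagents that add atoms: none
Why: Oxidative cleavage of the PMB ether by DDQ leaves the silyl ether, lactone and alkene untouched.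

Step 23
Reactants: 32 1α,19-diol
Product: 33 1α,19-diacetate (6-O-TBDPS)
Conditions: Ac2O, pyridine, DMAP (cat.), 23 °C
Reagents that add atoms: acetic anhydride, CC(=O)OC(C)=O
Why: DMAP-catalysed acetylation of the secondary C1 and neopentyl C19 hydroxyls while C6 stays silylated.

Step 24
Reactants: 33 1α,19-diacetate
Product: 34 C15 allylic alcohol
Conditions: SeO2 (0.5 equiv), t-BuOOH, CH2Cl2, 23 °C
Reagents that add atoms: tert-butyl hydroperoxide, CC(C)(C)OO (oxygen relayed by selenium dioxide, O=[Se]=O)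
Why: Selenium dioxide allylic oxidation (ene reaction then [2,3]-shift) at C15, the only allylic methylene, keeps the exocyclic alkene in place; the C15 configuration is lost in step 25.

Step 25
Reactants: 34 C15 allylic alcohol
Product: 35 15-oxo-16-ene (6-O-TBDPS)
Conditions: Dess–Martin periodinane, CH2Cl2, 0 → 23 °C
Reagents that add atoms: none
Why: Dess–Martin oxidation of the allylic alcohol gives the α-methylene cyclopentanone.

Step 26
Reactants: 35 15-oxo-16-ene (6-O-TBDPS)
Product: 36 CNP0105570.2 (target)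
Conditions: HF·pyridine, pyridine, THF, 0 → 23 °C
Reagents that add atoms: none
Why: Buffered fluoride cleavage of the primary TBDPS ether, under which the acetates, lactone and enone should be stable.

**Compound list**
1 | 3-[(tert-butyldimethylsilyl)oxy]propanal | O=CCCO[Si](C)(C)C(C)(C)C | starting material
2 | vinylmagnesium bromide | C=C[Mg]Br | starting material
3 | (±)-5-[(tert-butyldimethylsilyl)oxy]pent-1-en-3-ol | C=CC(O)CCO[Si](C)(C)C(C)(C)C | intermediate
4 | 5-[(tert-butyldimethylsilyl)oxy]pent-1-en-3-one | C=CC(=O)CCO[Si](C)(C)C(C)(C)C | intermediate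
5 | (Z)-3,5-bis[(tert-butyldimethylsilyl)oxy]penta-1,3-diene | C=C/C(O[Si](C)(C)C(C)(C)C)=C/CO[Si](C)(C)C(C)(C)C | intermediate
6 | citraconic anhydride (3-methylfuran-2,5-dione) | CC1=CC(=O)OC1=O | starting material
7 | (±)-5-(TBSO)-4-(TBSOCH2)-7a-methyl-3a,4,7,7a-tetrahydro-2-benzofuran-1,3-dione, cis-fused, C4 side chain cis to the anhydride ring (racemate; needed enantiomer drawn) | C[C@@]12CC=C(O[Si](C)(C)C(C)(C)C)[C@H](CO[Si](C)(C)C(C)(C)C)[C@@H]1C(=O)OC2=O | intermediate
8 | 4-(TBSO)-5-(TBSOCH2)-6-(methoxycarbonyl)-1-methylcyclohex-3-ene-1-carboxylic acid, CO2H, CO2Me and CH2OTBS mutually cis (C19 acid, C6 ester) | C[C@@]1(C(=O)O)CC=C(O[Si](C)(C)C(C)(C)C)[C@H](CO[Si](C)(C)C(C)(C)C)[C@@H]1C(=O)OC | intermediate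
9 | lithium 4-(TBSO)-5-(TBSOCH2)-6-(hydroxymethyl)-1-methylcyclohex-3-ene-1-carboxylate | C[C@@]1(C(=O)[O-])CC=C(O[Si](C)(C)C(C)(C)C)[C@H](CO[Si](C)(C)C(C)(C)C)[C@@H]1CO.[Li+] | intermediate (not isolated)
10 | 4-(TBSO)-5-(TBSOCH2)-6-(TBDPSOCH2)-1-methylcyclohex-3-ene-1-carboxylic acid, all three carbon arms cis | C[C@@]1(C(=O)O)CC=C(O[Si](C)(C)C(C)(C)C)[C@H](CO[Si](C)(C)C(C)(C)C)[C@@H]1CO[Si](c2ccccc2)(c3ccccc3)C(C)(C)C | intermediate
11 | [4-(TBSO)-5-(TBSOCH2)-6-(TBDPSOCH2)-1-methylcyclohex-3-en-1-yl]methanol (C19 alcohol) | C[C@@]1(CO)CC=C(O[Si](C)(C)C(C)(C)C)[C@H](CO[Si](C)(C)C(C)(C)C)[C@@H]1CO[Si](c2ccccc2)(c3ccccc3)C(C)(C)C | intermediate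
12 | C19 PMB ether of 11 (C1 TBS enol ether, C20 OTBS, C6 OTBDPS) | C[C@@]1(COCc4ccc(OC)cc4)CC=C(O[Si](C)(C)C(C)(C)C)[C@H](CO[Si](C)(C)C(C)(C)C)[C@@H]1CO[Si](c2ccccc2)(c3ccccc3)C(C)(C)C | intermediate
13 | 2-(hydroxymethyl)-4-methyl-4-(PMBOCH2)-3-(TBDPSOCH2)cyclohexan-1-one, three CH2O arms cis | C[C@@]1(COCc4ccc(OC)cc4)CCC(=O)[C@H](CO)[C@@H]1CO[Si](c2ccccc2)(c3ccccc3)C(C)(C)C | intermediate
14 | methanesulfonate of 13 at C20 | C[C@@]1(COCc4ccc(OC)cc4)CCC(=O)[C@H](COS(C)(=O)=O)[C@@H]1CO[Si](c2ccccc2)(c3ccccc3)C(C)(C)C | intermediate (not isolated)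
15 | 4-methyl-2-methylidene-4-(PMBOCH2)-3-(TBDPSOCH2)cyclohexan-1-one (C19 and C6 arms cis) | C[C@@]1(COCc4ccc(OC)cc4)CCC(=O)C(=C)[C@@H]1CO[Si](c2ccccc2)(c3ccccc3)C(C)(C)C | intermediate
16 | 4-methyl-2-methylidene-4-(PMBOCH2)-3-(TBDPSOCH2)cyclohexan-1-ol, OH cis to both CH2O arms (1α-OH) | C[C@@]1(COCc4ccc(OC)cc4)CC[C@H](O)C(=C)[C@@H]1CO[Si](c2ccccc2)(c3ccccc3)C(C)(C)C | intermediate
17 | O1 2-bromo-1-ethoxyethyl acetal of 16 (acetal epimers) | C[C@@]1(COCc4ccc(OC)cc4)CC[C@H](OC(CBr)OCC)C(=C)[C@@H]1CO[Si](c2ccccc2)(c3ccccc3)C(C)(C)C | intermediate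
18 | C10,C20 spiro-epoxide of 17 (epoxide epimers) | C[C@@]1(COCc4ccc(OC)cc4)CC[C@H](OC(CBr)OCC)C5(CO5)[C@@H]1CO[Si](c2ccccc2)(c3ccccc3)C(C)(C)C | intermediate
19 | 2,2,2-trifluoroethyl acrylate | C=CC(=O)OCC(F)(F)F | starting material
20 | open-chain adduct: C10 bearing C20H2OH (as titanium alkoxide) and CH2CH2CO2CH2CF3, C9 trans to O1 and C6 | C[C@@]1(COCc4ccc(OC)cc4)CC[C@H](OC(CBr)OCC)[C@@](CO)(CCC(=O)OCC(F)(F)F)[C@@H]1CO[Si](c2ccccc2)(c3ccccc3)C(C)(C)C | intermediate (not isolated)
21 | spirolactone (7,20-olide): ring A spiro-fused at C10 to a tetrahydropyran-2-one, C20 α, C9 β | C[C@@]1(COCc4ccc(OC)cc4)CC[C@H](OC(CBr)OCC)[C@@]5(CCC(=O)OC5)[C@@H]1CO[Si](c2ccccc2)(c3ccccc3)C(C)(C)C | intermediate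
22 | 8-(phenylselanyl) derivative of 21 | C[C@@]1(COCc4ccc(OC)cc4)CC[C@H](OC(CBr)OCC)[C@@]5(CC([Se]c6ccccc6)C(=O)OC5)[C@@H]1CO[Si](c2ccccc2)(c3ccccc3)C(C)(C)C | intermediate (not isolated)
23 | α,β-unsaturated spirolactone (C8=C9) | C[C@@]1(COCc4ccc(OC)cc4)CC[C@H](OC(CBr)OCC)[C@@]5(C=CC(=O)OC5)[C@@H]1CO[Si](c2ccccc2)(c3ccccc3)C(C)(C)C | intermediate
24 | allyltributylstannane | C=CC[Sn](CCCC)(CCCC)CCCC | starting material
25 | acetal-bridged tricyclic lactone: 2-ethoxytetrahydropyran O1–C12–C11–C9 cis-fused to the lactone and trans-fused to ring A; C8 allyl (epimers at C8 and C12) | C[C@@]1(COCc4ccc(OC)cc4)CC[C@H](OC(OCC)C6)[C@@]5([C@H]6C(CC=C)C(=O)OC5)[C@@H]1CO[Si](c2ccccc2)(c3ccccc3)C(C)(C)C | intermediate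
26 | 2,3-dibromopropene | C=C(Br)CBr | starting material
27 | C8-quaternary lactone: 2-bromoallyl (C15) cis to H-9, allyl (C14) cis to C11 | C[C@@]1(COCc4ccc(OC)cc4)CC[C@H](OC(OCC)C6)[C@@]5([C@H]6[C@@](CC=C)(CC(Br)=C)C(=O)OC5)[C@@H]1CO[Si](c2ccccc2)(c3ccccc3)C(C)(C)C | intermediate
28 | lactol of 27 (O1–C12 hemiacetal) | C[C@@]1(COCc4ccc(OC)cc4)CC[C@H](OC(O)C6)[C@@]5([C@H]6[C@@](CC=C)(CC(Br)=C)C(=O)OC5)[C@@H]1CO[Si](c2ccccc2)(c3ccccc3)C(C)(C)C | intermediate
29 | hydroxy triene: 1α-OH, C9 allyl (cis to C1), C8 allyl and 2-bromoallyl | C[C@@]1(COCc4ccc(OC)cc4)CC[C@H](O)[C@@]5([C@H](CC=C)[C@@](CC=C)(CC(Br)=C)C(=O)OC5)[C@@H]1CO[Si](c2ccccc2)(c3ccccc3)C(C)(C)C | intermediate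
30 | cis-fused cyclohexene lactone (ring C closed, C12=C13; C8 2-bromoallyl) | C[C@@]1(COCc4ccc(OC)cc4)CC[C@H](O)[C@@]5([C@@H]6CC=CC[C@]6(CC(Br)=C)C(=O)OC5)[C@@H]1CO[Si](c2ccccc2)(c3ccccc3)C(C)(C)C | intermediate
31 | 1α-hydroxy-19-(PMB-oxy)-6-(TBDPS-oxy)-6,7-seco-ent-kaur-16-en-7,20-olide | C=C1C[C@]23C[C@H]1CC[C@H]2[C@]1(COC3=O)[C@@H](O)CC[C@@](C)(COCc4ccc(OC)cc4)[C@H]1CO[Si](c5ccccc5)(c6ccccc6)C(C)(C)C | intermediate
32 | 1α,19-dihydroxy-6-(TBDPS-oxy)-6,7-seco-ent-kaur-16-en-7,20-olide | C=C1C[C@]23C[C@H]1CC[C@H]2[C@]1(COC3=O)[C@@H](O)CC[C@@](C)(CO)[C@H]1CO[Si](c5ccccc5)(c6ccccc6)C(C)(C)C | intermediate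
33 | 1α,19-diacetoxy-6-(TBDPS-oxy)-6,7-seco-ent-kaur-16-en-7,20-olide | C=C1C[C@]23C[C@H]1CC[C@H]2[C@]1(COC3=O)[C@@H](OC(C)=O)CC[C@@](C)(COC(C)=O)[C@H]1CO[Si](c5ccccc5)(c6ccccc6)C(C)(C)C | intermediate
34 | 1α,19-diacetoxy-15-hydroxy-6-(TBDPS-oxy)-6,7-seco-ent-kaur-16-en-7,20-olide (C15 configuration not defined) | C=C1C(O)[C@]23C[C@H]1CC[C@H]2[C@]1(COC3=O)[C@@H](OC(C)=O)CC[C@@](C)(COC(C)=O)[C@H]1CO[Si](c5ccccc5)(c6ccccc6)C(C)(C)C | intermediate
35 | 1α,19-diacetoxy-15-oxo-6-(TBDPS-oxy)-6,7-seco-ent-kaur-16-en-7,20-olide | C=C1C(=O)[C@]23C[C@H]1CC[C@H]2[C@]1(COC3=O)[C@@H](OC(C)=O)CC[C@@](C)(COC(C)=O)[C@H]1CO[Si](c5ccccc5)(c6ccccc6)C(C)(C)C | intermediate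
36 | CNP0105570.2: 1α,19-diacetoxy-6-hydroxy-15-oxo-6,7-seco-ent-kaur-16-en-7,20-olide | C=C1C(=O)[C@]23C[C@H]1CC[C@H]2[C@]1(COC3=O)[C@@H](OC(C)=O)CC[C@@](C)(COC(C)=O)[C@H]1CO | target

**Step count and risks**
Total step count: 26. Longest linear sequence: 26 steps (from 1).

The three steps most likely to fail:

1. Step 5. The rate difference between the two enantiomers may be too small, or methanol may also attack the C19 carbonyl of the matched enantiomer, so that the hemiester forms with low enantiomeric purity or as a regioisomer mixture; the acid produced may also protonate the enol ether. Fallback (classical resolution in place of kinetic resolution), setting out from 7: uncatalysed methanolysis (MeOH, Et3N, DMAP cat., CH2Cl2) at the less hindered C6 carbonyl gives the racemic hemiester F1. Salt formation with 1-phenylethylamine (whichever enantiomer gives the less soluble salt of the needed acid) and fractional crystallisation gives the 1-phenylethylammonium salt of the needed acid F2. Cold dilute acid liberates the acid, and the route is rejoined at 8.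

2. Step 14. The titanium(III)/zinc system may reduce the primary C–Br bond of the bromoacetal, or the epoxide may be deoxygenated before the C10 radical is captured. Fallback (the radical precursor is installed only after the coupling), setting out from 16: TESCl/imidazole gives the O1 triethylsilyl ether F3, and m-CPBA gives its spiro-epoxide F4. The same titanocene coupling with 19 gives the O1-TES spirolactone F5, and LDA/PhSeBr then H2O2 gives the O1-TES unsaturated spirolactone F6. HF·pyridine/pyridine in THF removes the triethylsilyl group selectively to give the 1α-hydroxy unsaturated spirolactone F7. Ethyl vinyl ether/NBS then converts this into the bromoacetal, and the route is rejoined at 23.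

3. Step 17. Alkylation of the hindered enolate held in the rigid acetal-bridged framework may be slow or poorly face-selective, because the incoming electrophile meets C5 in a 1,3-diaxial contact. Fallback (the bridge is opened first so that the lactone can relax), setting out from 25: 1 M aq. HCl/THF gives the C8-allyl lactol F8, and Wittig methylenation gives the 1α-hydroxy diallyl lactone F9. TESOTf/2,6-lutidine gives its O1 triethylsilyl ether F10. LDA then 26 alkylates the now flexible enolate anti to the C9 allyl group and gives the O1-TES C8-quaternary lactone F11. HF·pyridine/pyridine removes the triethylsilyl group, and the route is rejoined at 29.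

Further compounds
F1 | step 5 | racemic hemiester (C19 acid, C6 methyl ester; one enantiomer drawn) | C[C@@]1(C(=O)O)CC=C(O[Si](C)(C)C(C)(C)C)[C@H](CO[Si](C)(C)C(C)(C)C)[C@@H]1C(=O)OC
F2 | step 5 | 1-phenylethylammonium salt of the needed hemiester (the SMILES omits the configuration of the amine) | C[C@@]1(C(=O)[O-])CC=C(O[Si](C)(C)C(C)(C)C)[C@H](CO[Si](C)(C)C(C)(C)C)[C@@H]1C(=O)OC.CC([NH3+])c1ccccc1
F3 | step 14 | O1 triethylsilyl ether of 16 | C[C@@]1(COCc4ccc(OC)cc4)CC[C@H](O[Si](CC)(CC)CC)C(=C)[C@@H]1CO[Si](c2ccccc2)(c3ccccc3)C(C)(C)C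
F4 | step 14 | C10,C20 spiro-epoxide of the O1-TES ether | C[C@@]1(COCc4ccc(OC)cc4)CC[C@H](O[Si](CC)(CC)CC)C5(CO5)[C@@H]1CO[Si](c2ccccc2)(c3ccccc3)C(C)(C)C
F5 | step 14 | O1-TES spirolactone | C[C@@]1(COCc4ccc(OC)cc4)CC[C@H](O[Si](CC)(CC)CC)[C@@]5(CCC(=O)OC5)[C@@H]1CO[Si](c2ccccc2)(c3ccccc3)C(C)(C)C
F6 | step 14 | O1-TES unsaturated spirolactone (C8=C9) | C[C@@]1(COCc4ccc(OC)cc4)CC[C@H](O[Si](CC)(CC)CC)[C@@]5(C=CC(=O)OC5)[C@@H]1CO[Si](c2ccccc2)(c3ccccc3)C(C)(C)C
F7 | step 14 | 1α-hydroxy unsaturated spirolactone | C[C@@]1(COCc4ccc(OC)cc4)CC[C@H](O)[C@@]5(C=CC(=O)OC5)[C@@H]1CO[Si](c2ccccc2)(c3ccccc3)C(C)(C)C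
F8 | step 17 | C8-allyl lactol (from 25) | C[C@@]1(COCc4ccc(OC)cc4)CC[C@H](OC(O)C6)[C@@]5([C@H]6C(CC=C)C(=O)OC5)[C@@H]1CO[Si](c2ccccc2)(c3ccccc3)C(C)(C)C
F9 | step 17 | 1α-hydroxy C9,C8-diallyl lactone | C[C@@]1(COCc4ccc(OC)cc4)CC[C@H](O)[C@@]5([C@H](CC=C)C(CC=C)C(=O)OC5)[C@@H]1CO[Si](c2ccccc2)(c3ccccc3)C(C)(C)C
F10 | step 17 | O1 triethylsilyl ether of the diallyl lactone | C[C@@]1(COCc4ccc(OC)cc4)CC[C@H](O[Si](CC)(CC)CC)[C@@]5([C@H](CC=C)C(CC=C)C(=O)OC5)[C@@H]1CO[Si](c2ccccc2)(c3ccccc3)C(C)(C)C
F11 | step 17 | O1-TES C8-quaternary lactone (C15 cis to H-9) | C[C@@]1(COCc4ccc(OC)cc4)CC[C@H](O[Si](CC)(CC)CC)[C@@]5([C@H](CC=C)[C@@](CC=C)(CC(Br)=C)C(=O)OC5)[C@@H]1CO[Si](c2ccccc2)(c3ccccc3)C(C)(C)C
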